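**Plan**
Labels: ring A is the anisole ring and ring B the lactam (stereocentre C3). Ring C is the dienone: C1' C=O, C2' bearing C3, C3' OH, C4' H, C5' CH3, C6' with both prenyl groups.
Enabling feature: ring C is a cyclohexa-2,4-dienone with a quaternary C6', so it is the closed valence isomer of a dienylketene (C1' ketene carbon, C6' diene terminus). Its O–C1'–C2'(C3)–C3'–O array is the imprint of an alkoxyalkyne C2'≡C3'–OR on a vinylketene made of C1', C4', C5' and C6'.
Cuts: (a) C3'–OH back to OEt. (b) Both CH=CMe2 ends back to a dialdehyde, and this back to a spiro-cyclopentene, a temporary ring that ties the two arms together. (c) Ring C at C1'–C2', C3'–C4' and C1'–C6', giving a 3-(ethoxyethynyl)isoindolinone and a spiro-cyclobutenone. (d) C3–C(alkyne) and N–C(=O) of ring B.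
Forward: ring A is bought, ring B closes next and ring C closes last. The cyclopentene is then cleaved, a double Wittig reaction installs the prenyl groups, and the enol ether is hydrolysed.
Stereochemistry: the single stereocentre C3 is set by adding lithium ethoxyacetylide to a tert-butanesulfinyl aldimine and is only carried along afterwards.

Key step: step 9

Assumption: the acetylide is taken to add through the open, non-chelated transition state. It has to add to the Re face of the sulfinyl imine, and the tert-butanesulfinamide antipode that furnishes (1R)-8 is the one used.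
Remark: the descriptor at C3 reads R in the alkynyl compounds and S once C2' carries two oxygen-bearing branches. The spatial arrangement is the same throughout.

**Step 1**
Reactants: 1 methyl 3-methoxy-2-methylbenzoate
Product: 2 methyl 2-(bromomethyl)-3-methoxybenzoate
Conditions: NBS, AIBN (cat.), PhCF3, reflux
Reagents that add atoms: N-bromosuccinimide, O=C1CCC(=O)N1Br
Why: Wohl–Ziegler radical bromination attacks the only benzylic C–H bonds, and the ester-deactivated ring in a non-polar medium holds back ring bromination.

**Step 2**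
Reactants: 2 methyl 2-(bromomethyl)-3-methoxybenzoate
Product: 3 methyl 2-formyl-3-methoxybenzoate
Conditions: NMO, 4 Å MS, MeCN, rt
Reagents that add atoms: N-methylmorpholine N-oxide, C[N+]1([O-])CCOCC1
Why: Kornblum-type oxidation with an amine N-oxide (SN2 by the oxide oxygen, then loss of N-methylmorpholine) stops at the aldehyde and leaves the ester alone.

**Step 3**
Reactants: 3 methyl 2-formyl-3-methoxybenzoate, 4 2-methylpropane-2-sulfinamide (antipode chosen for the 1R configuration of 8)
Product: 5 methyl 2-{(E)-[(tert-butylsulfinyl)imino]methyl}-3-methoxybenzoate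
Conditions: CuSO4, CH2Cl2, rt
Reagents that add atoms: none
Why: Dehydrative condensation of an aldehyde with tert-butanesulfinamide gives the E-aldimine with sulfur unchanged, and avoiding titanium alkoxides rules out transesterification of the methyl ester.

**Step 4**
Reactants: 5 methyl 2-{(E)-[(tert-butylsulfinyl)imino]methyl}-3-methoxybenzoate, 6 ethoxyacetylene
Product: 8 methyl 2-{(1R)-1-[(tert-butylsulfinyl)amino]-3-ethoxyprop-2-yn-1-yl}-3-methoxybenzoate, via lithium ethoxyacetylide 7 (not isolated)
Conditions: 6, n-BuLi, THF, −78 °C; then 5, −78 °C; aq NH4Cl at −78 °C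
Reagents that add atoms: none
Why: 1,2-addition of a lithium alkoxyacetylide to an N-tert-butanesulfinyl aldimine through the open transition state (S=O s-cis to C=N, attack anti to tert-butyl, on the Re face with the chosen enantiomer) sets the stereocentre, the imine outruns the aryl ester at this temperature, and isolating 8 allows removal of the minor diastereomer.

**Step 5**
Reactants: 8 methyl 2-{(1R)-1-[(tert-butylsulfinyl)amino]-3-ethoxyprop-2-yn-1-yl}-3-methoxybenzoate
Product: 10 (3R)-3-(ethoxyethynyl)-4-methoxyisoindolin-1-one, via N-sulfinyl lactam 9 (not isolated)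
Conditions: LiN(SiMe3)2 (1.05 equiv), THF, −78 → 0 °C; aq NH4Cl
Reagents that add atoms: none
Why: The sulfinamide anion closes ring B on the neighbouring ester (5-exo-trig lactamisation) and the released methoxide attacks sulfur of the N-acylsulfinamide, a sulfinyl transfer of the type known from N-sulfinyloxazolidinones, so the auxiliary leaves without the acid that would hydrate the ynol ether.

**Step 6**
Reactants: 11 cyclopent-3-ene-1-carboxylic acid
Product: 12 cyclopent-3-ene-1-carbonyl chloride
Conditions: (COCl)2, DMF (cat.), CH2Cl2, 0 °C → rt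
Reagents that add atoms: oxalyl chloride, O=C(Cl)C(=O)Cl
Why: Standard acid chloride formation through the chloroiminium catalyst, to which the ring alkene is inert.

**Step 7**
Reactants: 12 cyclopent-3-ene-1-carbonyl chloride, 6 ethoxyacetylene
Product: 14 3-ethoxyspiro[3.4]octa-2,6-dien-1-one, via ketene 13 (not isolated)
Conditions: Et3N, Et2O, rt → reflux
Reagents that add atoms: none
Why: Dehydrochlorination gives the dialkylketene, which undergoes the classical regiospecific ketene–ethoxyacetylene [2+2] cycloaddition (alkyne CH to the ketene carbonyl carbon) to a 3-ethoxycyclobutenone, as known for cycloalkanecarbonyl chlorides.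

**Step 8**
Reactants: 14 3-ethoxyspiro[3.4]octa-2,6-dien-1-one
Product: 16 3-methylspiro[3.4]octa-2,6-dien-1-one, via carbinol 15 (not isolated)
Conditions: MeLi, Et2O, −78 °C; then 1 M HCl, 0 °C → rt
Reagents that add atoms: methyllithium, [Li]C; water, O
Why: Stork–Danheiser transposition (1,2-addition to the vinylogous ester, then acid-induced ionisation and enol ether hydrolysis) places the methyl group on C3 and keeps the spiro carbon next to the new carbonyl.

**Step 9**
Reactants: 10 (3R)-3-(ethoxyethynyl)-4-methoxyisoindolin-1-one, 16 3-methylspiro[3.4]octa-2,6-dien-1-one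
Product: 20 (3S)-3-(8-ethoxy-10-methyl-6-oxospiro[4.5]deca-2,7,9-trien-7-yl)-4-methoxyisoindolin-1-one, via vinylketene 17 (not isolated), via vinylcyclobutenone 18 (not isolated), via dienylketene 19 (not isolated)
Conditions: 16 (2 equiv), BHT (cat.), toluene (0.5 M), sealed tube, 110 °C, then 135 °C
Reagents that add atoms: none
Why: Proposed new method: heating opens 16 by 4π electrocyclic cleavage of the C(=O)–C(spiro) bond to vinylketene 17, whose ketene C=C takes up the ynol ether of 10 in a [2+2] cycloaddition to 18, a second 4π opening gives dienylketene 19, and a disrotatory 6π electrocyclisation joins the ketene carbon C1' to the fully substituted diene terminus C6'. The closest known reaction is the Danheiser benzannulation of cyclobutenones with alkoxyalkynes; new is the 4,4-disubstituted spiro-cyclobutenone, which leaves no hydrogen on C6' so that the cascade must halt at the cyclohexa-2,4-dienone, a closure known by itself from the thermal return of the dienylketenes of the Barton–Quinkert photolysis and from the cyclohexadienone annulation of β,β-disubstituted alkenyl chromium carbene complexes. Ring C, the only ring closed, forms in the 6π electrocyclic mode at C1'–C6' after C1'–C2' and C3'–C4' were made in the [2+2] event. No lasting stereocentre is created (C4 of 18 is erased on ring opening and C6' bears two equal arms), and C3 is a bystander in a medium free of acid and base, so its configuration is carried over. Regioselectivity follows from polarity, since the nucleophilic alkyne carbon that bears C3 bonds to the ketene carbonyl carbon and the oxygen-bearing carbon bonds to the ketene CH, which puts C3 between the two oxygenated carbons. Chemoselectivity of 17 for the alkyne is secured by the temporary cyclopentene, which holds both allylic C=C arms where they cannot fold onto the ketene (free prenyl arms would be taken by the intramolecular ketene–alkene [2+2] that leads to bicyclo[3.1.1]heptenones) and also blocks the Cope and retro-Claisen shifts of a 6-allyl dienone at this temperature, while the lactam N–H is a far poorer ketenophile than the ynol ether.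

**Step 10**
Reactants: 20 (3S)-3-(8-ethoxy-10-methyl-6-oxospiro[4.5]deca-2,7,9-trien-7-yl)-4-methoxyisoindolin-1-one
Product: 22 3-ethoxy-2-[(1S)-7-methoxy-3-oxoisoindolin-1-yl]-5-methyl-6,6-bis(2-oxoethyl)cyclohexa-2,4-dien-1-one, via cis-diol 21 (not isolated)
Conditions: OsO4 (cat.), NaIO4, 2,6-lutidine, dioxane–H2O, rt
Reagents that add atoms: OsO4, O=[Os](=O)(=O)=O; NaIO4, [Na+].[O-]I(=O)(=O)=O; water, O
Why: Lemieux–Johnson cleavage takes the temporary ring apart, because OsO4 prefers the only isolated cis-disubstituted alkene over the two conjugated, more substituted and electron-poorer C=C bonds of the vinylogous ester.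

**Step 11**
Reactants: 22 3-ethoxy-2-[(1S)-7-methoxy-3-oxoisoindolin-1-yl]-5-methyl-6,6-bis(2-oxoethyl)cyclohexa-2,4-dien-1-one, 23 isopropyltriphenylphosphonium iodide
Product: 25 3-ethoxy-2-[(1S)-7-methoxy-3-oxoisoindolin-1-yl]-5-methyl-6,6-bis(3-methylbut-2-en-1-yl)cyclohexa-2,4-dien-1-one, via ylide 24 (not isolated)
Conditions: 23, n-BuLi, THF, 0 °C; then 22, −78 → 0 °C (excess ylide)
Reagents that add atoms: none
Why: Twofold Wittig olefination with the non-stabilised isopropylidene ylide is much faster at the two aldehydes than at the hindered vinylogous ester carbonyl or the lactam, and the extra ylide that removes the N–H proton leaves an anion that shields C3–H from deprotonation.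

**Step 12**
Reactants: 25 3-ethoxy-2-[(1S)-7-methoxy-3-oxoisoindolin-1-yl]-5-methyl-6,6-bis(3-methylbut-2-en-1-yl)cyclohexa-2,4-dien-1-one
Product: 26 (3S)-3-[2-hydroxy-4-methyl-5,5-bis(3-methylbut-2-en-1-yl)-6-oxocyclohexa-1,3-dien-1-yl]-4-methoxyisoindolin-1-one
Conditions: 1 M NaOH, THF–MeOH, rt → 40 °C; then 1 M HCl to pH 4, 0 °C
Reagents that add atoms: sodium hydroxide, [Na+].[OH-]
Why: Vinylogous saponification (hydroxide adds to C3', ethoxide leaves) gives the stabilised 1,3-diketonate, which resists retro-Mannich loss of the lactam nitrogen so that C3 holds, and the basic medium spares the prenyl groups that acid would cyclise onto the enol oxygen.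

**Compound list**
1 | methyl 3-methoxy-2-methylbenzoate | COC(=O)c1cccc(OC)c1C | starting material
2 | methyl 2-(bromomethyl)-3-methoxybenzoate | COC(=O)c1cccc(OC)c1CBr | intermediate
3 | methyl 2-formyl-3-methoxybenzoate | COC(=O)c1cccc(OC)c1C=O | intermediate
4 | 2-methylpropane-2-sulfinamide (one enantiomer; sulfur stereochemistry not shown here or in 5, 8 and 9) | CC(C)(C)S(=O)N | starting material
5 | methyl 2-{(E)-[(tert-butylsulfinyl)imino]methyl}-3-methoxybenzoate | CC(C)(C)S(=O)/N=C/c1c(OC)cccc1C(=O)OC | intermediate
6 | ethoxyacetylene | CCOC#C | starting material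
7 | lithium ethoxyacetylide | [Li]C#COCC | intermediate
8 | methyl 2-{(1R)-1-[(tert-butylsulfinyl)amino]-3-ethoxyprop-2-yn-1-yl}-3-methoxybenzoate | COC(=O)c1cccc(OC)c1[C@@H](C#COCC)NS(=O)C(C)(C)C | intermediate
9 | (3R)-2-(tert-butylsulfinyl)-3-(ethoxyethynyl)-4-methoxyisoindolin-1-one | COc1cccc2c1[C@@H](C#COCC)N(S(=O)C(C)(C)C)C2=O | intermediate
10 | (3R)-3-(ethoxyethynyl)-4-methoxyisoindolin-1-one | COc1cccc2c1[C@@H](C#COCC)NC2=O | intermediate
11 | cyclopent-3-ene-1-carboxylic acid | OC(=O)C1CC=CC1 | starting material
12 | cyclopent-3-ene-1-carbonyl chloride | ClC(=O)C1CC=CC1 | intermediate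
13 | (cyclopent-3-en-1-ylidene)methanone (ketene) | O=C=C1CC=CC1 | intermediate
14 | 3-ethoxyspiro[3.4]octa-2,6-dien-1-one | CCOC1=CC(=O)C12CC=CC2 | intermediate
15 | 3-ethoxy-1-methylspiro[3.4]octa-2,6-dien-1-ol (racemic) | CCOC1=CC(C)(O)C12CC=CC2 | intermediate
16 | 3-methylspiro[3.4]octa-2,6-dien-1-one | CC1=CC(=O)C12CC=CC2 | intermediate
17 | 3-(cyclopent-3-en-1-ylidene)but-1-en-1-one (vinylketene) | O=C=CC(C)=C1CC=CC1 | intermediate
18 | 4-[1-(cyclopent-3-en-1-ylidene)ethyl]-3-ethoxy-2-[(1S)-7-methoxy-3-oxoisoindolin-1-yl]cyclobut-2-en-1-one (both C4 epimers) | COc1cccc2c1[C@@H](C3=C(OCC)C(C(C)=C4CC=CC4)C3=O)NC2=O | intermediate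
19 | (3E)-5-(cyclopent-3-en-1-ylidene)-3-ethoxy-2-[(1S)-7-methoxy-3-oxoisoindolin-1-yl]hexa-1,3-dien-1-one (dienylketene) | COc1cccc2c1[C@@H](C(=C=O)/C(OCC)=C\C(C)=C3CC=CC3)NC2=O | intermediate
20 | (3S)-3-(8-ethoxy-10-methyl-6-oxospiro[4.5]deca-2,7,9-trien-7-yl)-4-methoxyisoindolin-1-one | COc1cccc2c1[C@@H](C3=C(OCC)C=C(C)C4(CC=CC4)C3=O)NC2=O | intermediate
21 | (3S)-3-(8-ethoxy-2,3-dihydroxy-10-methyl-6-oxospiro[4.5]deca-7,9-dien-7-yl)-4-methoxyisoindolin-1-one (cis-diol) | COc1cccc2c1[C@@H](C3=C(OCC)C=C(C)C4(CC(O)C(O)C4)C3=O)NC2=O | intermediate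
22 | 3-ethoxy-2-[(1S)-7-methoxy-3-oxoisoindolin-1-yl]-5-methyl-6,6-bis(2-oxoethyl)cyclohexa-2,4-dien-1-one | COc1cccc2c1[C@@H](C3=C(OCC)C=C(C)C(CC=O)(CC=O)C3=O)NC2=O | intermediate
23 | isopropyltriphenylphosphonium iodide | CC(C)[P+](c1ccccc1)(c1ccccc1)c1ccccc1.[I-] | starting material
24 | isopropylidenetriphenylphosphorane | CC(C)=P(c1ccccc1)(c1ccccc1)c1ccccc1 | intermediate
25 | 3-ethoxy-2-[(1S)-7-methoxy-3-oxoisoindolin-1-yl]-5-methyl-6,6-bis(3-methylbut-2-en-1-yl)cyclohexa-2,4-dien-1-one | COc1cccc2c1[C@@H](C3=C(OCC)C=C(C)C(CC=C(C)C)(CC=C(C)C)C3=O)NC2=O | intermediate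
26 | (3S)-3-[2-hydroxy-4-methyl-5,5-bis(3-methylbut-2-en-1-yl)-6-oxocyclohexa-1,3-dien-1-yl]-4-methoxyisoindolin-1-one | COc1cccc2c1[C@@H](C1=C(O)C=C(C)C(CC=C(C)C)(CC=C(C)C)C1=O)NC2=O | target

Total step count: 12.
Longest linear sequence: 9 steps (steps 1–5 and 9–12). Steps 6–8 form the short side branch.

**Steps most likely to fail**

**Step 9 (labelled step).**
- What may go wrong: the bulky alkenyl group must rotate inward in the second ring opening, and this may be slow.
- The ynol ether may be lost by retro-ene fragmentation before it is captured.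
- A [1,5]-hydrogen shift from the ring CH2 lying cis to the ketene may drain the vinylketene.
- The ketene may acylate the lactam nitrogen.

The fallback uses known chemistry only, sets out from 10 and comes back at 25. It still closes ring C last. 3-Methylcyclobut-2-en-1-one F1 is made from commercial 3-ethoxycyclobut-2-en-1-one with MeLi and dilute HCl, as in step 8. Heating 10 with it in toluene is the ordinary aromatic Danheiser benzannulation and should give the phenol (3S)-3-(2-ethoxy-6-hydroxy-4-methylphenyl)-4-methoxyisoindolin-1-one F2. The sodium phenoxide (NaH, toluene) is C-alkylated at the free ortho carbon with prenyl bromide to give (3S)-3-[2-ethoxy-6-hydroxy-4-methyl-5-(3-methylbut-2-en-1-yl)phenyl]-4-methoxyisoindolin-1-one F3. A second treatment with NaH and prenyl bromide in toluene is an alkylative dearomatisation at the now substituted ortho carbon and should deliver 25. Steps 10 and 11 are then not needed.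

**Step 5.**
- What may go wrong: C3 may epimerise by deprotonation of the acidified C3–H in the N-sulfinyl lactam.
- Methoxide may attack the hindered sulfur only sluggishly, so that the auxiliary stays on.

The fallback sets out from 3 and comes back at 10. It gives up the auxiliary in favour of a racemic synthesis with resolution.
- Ammonia in MeOH converts 3 into 3-hydroxy-4-methoxyisoindolin-1-one F4.
- Benzenesulfinic acid in aqueous formic acid gives 4-methoxy-3-(phenylsulfonyl)isoindolin-1-one F5.
- Two equivalents of 7 in THF at −78 °C first eliminate sulfinate to the cyclic N-acylimine and then add to it, giving racemic 3-(ethoxyethynyl)-4-methoxyisoindolin-1-one F6.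
- Preparative chromatography on a chiral stationary phase provides 10.

**Step 11.**
- What may go wrong: the basic ylide may cause enolisation and aldol chemistry of the dialdehyde.
- The ylide may deprotonate the vinylogously acidic C5' methyl group.
- The second olefination may remain incomplete.

The fallback sets out from 22 and comes back at 25, and it avoids strong base. A twofold Nozaki–Hiyama–Kishi addition of 2-bromopropene (CrCl2, NiCl2 cat., DMF) gives the bis(allylic alcohol) 3-ethoxy-6,6-bis(2-hydroxy-3-methylbut-3-en-1-yl)-2-[(1S)-7-methoxy-3-oxoisoindolin-1-yl]-5-methylcyclohexa-2,4-dien-1-one F7. Mitsunobu displacement with 2-nitrobenzenesulfonylhydrazide (PPh3, DEAD, THF, −30 °C → rt) and loss of the sulfinic acid gives the bis(allylic diazene) F8. This loses nitrogen in a retro-ene reaction with 1,3-transposition of each alkene, which should give the two prenyl groups of 25.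

**Further compounds**
F1 | step 9 | 3-methylcyclobut-2-en-1-one | CC1=CC(=O)C1
F2 | step 9 | (3S)-3-(2-ethoxy-6-hydroxy-4-methylphenyl)-4-methoxyisoindolin-1-one | COc1cccc2c1[C@@H](c3c(OCC)cc(C)cc3O)NC2=O
F3 | step 9 | (3S)-3-[2-ethoxy-6-hydroxy-4-methyl-5-(3-methylbut-2-en-1-yl)phenyl]-4-methoxyisoindolin-1-one | COc1cccc2c1[C@@H](c3c(OCC)cc(C)c(CC=C(C)C)c3O)NC2=O
F4 | step 5 | 3-hydroxy-4-methoxyisoindolin-1-one (racemic) | COc1cccc2c1C(O)NC2=O
F5 | step 5 | 4-methoxy-3-(phenylsulfonyl)isoindolin-1-one (racemic) | COc1cccc2c1C(S(=O)(=O)c3ccccc3)NC2=O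
F6 | step 5 | racemic 3-(ethoxyethynyl)-4-methoxyisoindolin-1-one | COc1cccc2c1C(C#COCC)NC2=O
F7 | step 11 | 3-ethoxy-6,6-bis(2-hydroxy-3-methylbut-3-en-1-yl)-2-[(1S)-7-methoxy-3-oxoisoindolin-1-yl]-5-methylcyclohexa-2,4-dien-1-one | COc1cccc2c1[C@@H](C3=C(OCC)C=C(C)C(CC(O)C(C)=C)(CC(O)C(C)=C)C3=O)NC2=O
F8 | step 11 | 6,6-bis(2-diazenyl-3-methylbut-3-en-1-yl)-3-ethoxy-2-[(1S)-7-methoxy-3-oxoisoindolin-1-yl]-5-methylcyclohexa-2,4-dien-1-one | COc1cccc2c1[C@@H](C3=C(OCC)C=C(C)C(CC(N=N)C(C)=C)(CC(N=N)C(C)=C)C3=O)NC2=O
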